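Late in a run the complex with one exchanged is a small remainder in slow decline: the north-east run reads 9% at 6.00 h and 7% at 10.0 h. The flask has that run's starting complex but less incoming ligand, so the readings have to be carried across.

| flask | starting complex | incoming ligand | remark | time |
|---|---|---|---|---|
| south | 0.56 M | 1.2 M | run made earlier |  |
| south-west | 0.88 M | 1.2 M | run made earlier |  |
| north-east | 0.40 M | 1.8 M | run made earlier |  |
| flask | 0.40 M | 1.20 M |  | 12 h |

| run | time / h | complex with one exchanged / % | complex with two exchanged / % | starting complex / % |
|---|---|---|---|---|
| south | 2.50 | 21 | 15 | 62 |
| south | 5.00 | 14 | 27 | 39 |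
| south | 8.00 | 11 | 35 | 34 |
| south | 10.0 | 10 | 39 | 27 |
| south | 12.0 | 8 | 42 | 24 |
| south | 15.0 | 8 | 48 | 25 |
| south-west | 1.00 | 15 | 3 | 78 |
| south-west | 3.00 | 19 | 16 | 59 |
| south-west | 5.00 | 14 | 23 | 47 |
| south-west | 8.00 | 12 | 31 | 39 |
| south-west | 12.0 | 5 | 36 | 35 |
| south-west | 15.0 | 5 | 37 | 32 |
| north-east | 1.33 | 20 | 9 | 62 |
| north-east | 4.00 | 14 | 38 | 27 |
| north-east | 6.00 | 9 | 48 | 23 |
| north-east | 10.0 | 7 | 57 | 14 |
| north-east | 15.0 | 5 | 67 | 13 |

(standard deviation of a reading: 1.5 percentage points)

- percentages count the starting complex that a species holds: one idle adduct counts as two
- complex with two exchanged is meant together with its idle adduct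
- the analysis behind the earlier runs scatters by 1.5 percentage points, standard deviation
- what may be going on: starting complex + complex with two exchanged <-> idle adduct; complex with one exchanged + incoming ligand <-> leaving ligand + complex with two exchanged; starting complex + incoming ligand <-> leaving ligand + complex with one exchanged
- in an amount of complex with two exchanged, one idle adduct counts as one complex with two exchanged

- equivalents of incoming ligand to starting complex, everything else as given, that leave most complex with one exchanged at 12 h
- the amount of complex with one exchanged then, in percent of the starting complex charged
- the amount of complex with one exchanged with the amounts as given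

The forward rates of both exchanges go with the first power of incoming ligand, so at one charge of starting complex a run is placed roughly by 864 M·min, the ligand exposure, charged incoming ligand times time. This yardstick counts the charge and leaves out both the ligand spent and the way back, so it can give an estimated bracket and no exact place. The north-east readings stand at exposures 648 M·min and 1080 M·min, on either side of the flask, so the estimate puts the flask below about 9% and above about 7%. The flask's exposure falls midway, at 8.00 h of that run, which gives 8.00%. The flask has 3.00 equivalents against 4.50, fewer, so it spends a larger share of its ligand and lags at equal exposure; the reckoning here therefore commits to the upper half of the bracket.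

The forecast gives 7.5% (6% to 9.5%), inside the bracket but below its middle, and a best of 12.5% at 0.85 equiv, arguing: “Fewer equivalents slow the second exchange, so the mono peak arrives later.”

The flask gives 8.23%, and its best is 15.2% at 0.823 equiv.

    starting complex + complex with two exchanged ⇌ idle adduct, settled at all times (K = 7.20 L mol⁻¹)
    complex with one exchanged + incoming ligand ⇌ leaving ligand + complex with two exchanged (K = 5.40, k = 1.00 × 10⁻⁴ L mol⁻¹ s⁻¹)
    starting complex + incoming ligand ⇌ leaving ligand + complex with one exchanged (K = 0.290, k = 4.70 × 10⁻⁵ L mol⁻¹ s⁻¹)

At 1.93 h the forward second exchange gives the complex with one exchanged a half-life of 1.8 h, short against 12 h. At 12 h it is made at 0.679 of the rate at which it is used, so it is still falling, and the flask's exposure of 864 M·min finds it in the upper half of the bracket. The neighbour with 0.48 M of incoming ligand has exposure 346 M·min, which is 3.20 h of the north-east run, between its readings of 20% and 14%, and that neighbour holds 14.3%.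

The numbers in the tables were generated by integration for substances that don't exist; scatter was added.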